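**Retrosynthetic overview**
1. The N–H amine comes from hydrogenolysis of an N-(2-hydroxy-1-phenylethyl) group; the C5–C1' biaryl bond comes from a Suzuki–Miyaura coupling of a 5-bromo-tetrahydroisoquinoline with a 1-naphthyl boronate.
2. The oxygenated ring of the naphthalene is built by a Dötz benzannulation (aryl methoxycarbene complex of chromium + propyne), which places 1-OH (coupling handle), 2-Me, 4-OMe and 5-OMe in one step.
3. The nitrogen ring is cut at C3–C4 and C1–C8a. In one flask a 3,5-dimethoxybenzyl Grignard reagent adds to the acetaldehyde oxazolidine of (R)-phenylglycinol (C3–C4); acidification then lets a second acetaldehyde unit, present from the start as its diethyl acetal, close the ring by Pictet–Spengler reaction (C1–C8a).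
4. Enabling feature: C1 and C3 are two CH(CH3) carbons on the one nitrogen N2, that is, two acetaldehyde carbons (latent iminium carbons) held trans. C4 and C8a are a benzylic carbon and the neighbouring ring carbon that lies ortho to the C8 methoxy group and para to the C6 methoxy group, a 1,3-C,C-dinucleophile. The heterocycle is therefore a formal (3+3) union.
5. Ring order: ring A is bought, the nitrogen ring is closed in the key step, the second naphthalene ring is built by benzannulation, and the two halves are joined last.

Key step: step 3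

Assumption: the target structure does not define the configuration of the C5–C1' biaryl axis, so it is not controlled; the route should give the (1S,3S) compound as both atropo-diastereomers, separable if one is wanted.

**Step 1**
Reactants: 1 (R)-phenylglycinol [(2R)-2-amino-2-phenylethanol]; 2 acetaldehyde
Product: 3 the oxazolidine (4R)-2-methyl-4-phenyl-1,3-oxazolidine (both C2 epimers; ring tautomer of the hydroxy imine)
Conditions: MgSO4, CH2Cl2, 0 °C → rt
Reagents that add atoms: none
Why: Condensation of a 1,2-amino alcohol with an aldehyde (oxazolidine formation) should go to completion with a drying agent, and the configuration at C2 of the ring is irrelevant because that carbon becomes the sp2 imine carbon when the ring opens in step 3.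

**Step 2**
Reactants: 4 3,5-dimethoxybenzyl chloride
Product: 5 (3,5-dimethoxybenzyl)magnesium chloride (titrated THF solution; used directly)
Conditions: Mg turnings (activated with BrCH2CH2Br), THF, 0 °C, slow addition
Reagents that add atoms: magnesium, [Mg]
Why: Magnesium inserts into the benzylic C–Cl bond (Grignard reagent formation), and slow addition at 0 °C in dilute solution should keep Wurtz homocoupling small.

**Step 3**
Reactants: 5 (3,5-dimethoxybenzyl)magnesium chloride; 3 the oxazolidine (4R)-2-methyl-4-phenyl-1,3-oxazolidine; 6 acetaldehyde diethyl acetal (1,1-diethoxyethane)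
Product: 10 the tetrahydroisoquinoline (1S,3S)-2-[(1R)-2-hydroxy-1-phenylethyl]-6,8-dimethoxy-1,3-dimethyl-1,2,3,4-tetrahydroisoquinoline, via amino alcohol 7 (not isolated), via oxazolidine 8 (not isolated), via iminium trifluoroacetate 9 (not isolated)
Conditions: 3 + 6 (4 equiv) in THF; 5 (2.3 equiv), −40 °C → rt; then CF3CO2H (10 equiv), CH2Cl2, 0 → 40 °C, same flask; K2CO3, MeOH, H2O work-up
Reagents that add atoms: none
Why: Mechanism: one equivalent of 5 deprotonates 3 and opens it to the (E)-imine whose nitrogen and alkoxide oxygen chelate magnesium, and a further equivalent delivers the benzylic carbon to the imine carbon from the face opposite to the phenyl group of this five-membered chelate, which should set C3 as S and gives 7 on protonation (Grignard addition to a phenylglycinol-derived 1,3-oxazolidine). Acid then lets the acetal 6, inert until now, hand its ethylidene unit to the amino alcohol (transient oxazolidine 8, closed 5-endo-trig by oxygen and reopened by acid), and the resulting iminium ion 9 is attacked by the ring carbon ortho to the side chain, which is ortho to one methoxy group and para to the other, in a 6-endo-trig Pictet–Spengler closure of the nitrogen ring. The closest known reaction types are the organomagnesium opening of chiral oxazolidines and the Pictet–Spengler reaction of N-alkyl 1-arylpropan-2-amines with acetaldehyde acetals in CF3CO2H; run back to back they amount to a formal (3+3) annulation of a C,C-dinucleophile with two aldehyde carbons on one nitrogen. C1 is controlled by C3 and by the bulky N-substituent: in the chair-like transition state the C3 methyl group should sit pseudoaxial to avoid the N-substituent and the arene should add to the (E)-iminium ion so that the C1 methyl group ends up trans to it, as is known for N-benzyl analogues, giving (1S,3S). The step needs addition to the enolisable imine to beat α-deprotonation (benzylic Grignard reagents are strongly nucleophilic and weakly basic, and chelation activates the imine), it needs 6 to survive the Grignard stage (acetals do not react with Grignard reagents in THF at or below room temperature), and the site of ring closure is not an issue because the two positions ortho to the side chain are equivalent while the position between the methoxy groups cannot reach the iminium carbon. The hydroxy-phenylethyl group on nitrogen therefore acts as chiral controller, as the bulky group that enforces the trans closure and as the nitrogen protecting group for steps 4 and 9.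

**Step 4**
Reactants: 10 the tetrahydroisoquinoline (1S,3S)-2-[(1R)-2-hydroxy-1-phenylethyl]-6,8-dimethoxy-1,3-dimethyl-1,2,3,4-tetrahydroisoquinoline
Product: 11 the aryl bromide (1S,3S)-5-bromo-2-[(1R)-2-hydroxy-1-phenylethyl]-6,8-dimethoxy-1,3-dimethyl-1,2,3,4-tetrahydroisoquinoline
Conditions: NBS (1.0 equiv), CF3CO2H (1.1 equiv), MeCN, −20 → 0 °C
Reagents that add atoms: N-bromosuccinimide, O=C1CCC(=O)N1Br
Why: Electrophilic aromatic bromination of the ammonium salt should take place at C5, which is ortho to the C6 methoxy group and para to the C8 methoxy group and less hindered than C7 between the two methoxy groups, while protonation of the amine blocks N-bromination and oxidation next to nitrogen.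

**Step 5**
Reactants: 12 anisole; 13 hexacarbonylchromium Cr(CO)6
Product: 16 pentacarbonyl[methoxy(2-methoxyphenyl)methylidene]chromium, via aryllithium 14 (not isolated), via lithium acyl chromate 15 (not isolated)
Conditions: n-BuLi, TMEDA, Et2O, 0 °C → rt; Cr(CO)6, Et2O, 0 °C → rt; Me3OBF4, CH2Cl2, 0 °C
Reagents that add atoms: trimethyloxonium tetrafluoroborate (Me3OBF4), C[O+](C)C.F[B-](F)(F)F
Why: Directed ortho-lithiation of anisole, addition of the aryllithium to a CO ligand of Cr(CO)6 and O-methylation of the acyl chromate is the standard synthesis of a Fischer carbene complex.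

**Step 6**
Reactants: 16 pentacarbonyl[methoxy(2-methoxyphenyl)methylidene]chromium; 17 propyne
Product: 19 the naphthol 4,5-dimethoxy-2-methylnaphthalen-1-ol, via tricarbonylchromium naphthol complex 18 (not isolated)
Conditions: propyne (5 equiv), THF, 55 °C, sealed tube; then air, MeCN, rt
Reagents that add atoms: none
Why: Dötz benzannulation: loss of CO, insertion of propyne and of a CO ligand, ring closure onto the free ortho carbon of the aryl group and tautomerisation build the new benzene ring with the carbene carbon as C4 (OMe), the CO-derived carbon as C1 (OH) and the methyl group of the terminal alkyne next to the hydroxyl group at C2, and air then releases the naphthol from chromium.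

**Step 7**
Reactants: 19 the naphthol 4,5-dimethoxy-2-methylnaphthalen-1-ol
Product: 20 the triflate 4,5-dimethoxy-2-methylnaphthalen-1-yl trifluoromethanesulfonate
Conditions: Tf2O, pyridine, CH2Cl2, 0 °C
Reagents that add atoms: trifluoromethanesulfonic anhydride, O=S(=O)(OS(=O)(=O)C(F)(F)F)C(F)(F)F
Why: O-Sulfonylation of the naphthol (aryl triflate formation) turns the C1 oxygen into a leaving group for cross-coupling.

**Step 8**
Reactants: 20 the triflate 4,5-dimethoxy-2-methylnaphthalen-1-yl trifluoromethanesulfonate
Product: 21 the boronate 2-(4,5-dimethoxy-2-methylnaphthalen-1-yl)-4,4,5,5-tetramethyl-1,3,2-dioxaborolane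
Conditions: B2pin2, Pd(dppf)Cl2 (3 mol%), KOAc, 1,4-dioxane, 90 °C
Reagents that add atoms: bis(pinacolato)diboron, CC1(C)OB(OC1(C)C)B1OC(C)(C)C(C)(C)O1
Why: Miyaura borylation of an aryl triflate (oxidative addition to zerovalent palladium, acetate-assisted transmetalation with B2pin2, reductive elimination) should give the pinacol boronate despite the ortho methyl group.

**Step 9**
Reactants: 11 the aryl bromide (1S,3S)-5-bromo-2-[(1R)-2-hydroxy-1-phenylethyl]-6,8-dimethoxy-1,3-dimethyl-1,2,3,4-tetrahydroisoquinoline; 21 the boronate 2-(4,5-dimethoxy-2-methylnaphthalen-1-yl)-4,4,5,5-tetramethyl-1,3,2-dioxaborolane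
Product: 22 the biaryl (1S,3S)-5-(4,5-dimethoxy-2-methylnaphthalen-1-yl)-2-[(1R)-2-hydroxy-1-phenylethyl]-6,8-dimethoxy-1,3-dimethyl-1,2,3,4-tetrahydroisoquinoline (both configurations of the axis)
Conditions: Pd(OAc)2 (5 mol%), SPhos (10 mol%), K3PO4, toluene/H2O (10:1), 100 °C
Reagents that add atoms: none
Why: Suzuki–Miyaura coupling with the bulky electron-rich ligand SPhos, which is established for tetra-ortho-substituted biaryls, forms the C5–C1' bond; the amine is tertiary and the alcohol is tolerated, and both configurations of the new hindered axis are expected to form.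

**Step 10**
Reactants: 22 the biaryl (1S,3S)-5-(4,5-dimethoxy-2-methylnaphthalen-1-yl)-2-[(1R)-2-hydroxy-1-phenylethyl]-6,8-dimethoxy-1,3-dimethyl-1,2,3,4-tetrahydroisoquinoline
Product: 23 the target (1S,3S)-5-(4,5-dimethoxy-2-methylnaphthalen-1-yl)-6,8-dimethoxy-1,3-dimethyl-1,2,3,4-tetrahydroisoquinoline
Conditions: H2 (4 bar), Pd(OH)2/C, MeOH/AcOH (10:1), rt
Reagents that add atoms: none
Why: Hydrogenolysis of the exocyclic benzylic C–N bond (N-debenzylation) removes the auxiliary as 2-phenylethanol, while the endocyclic C–N bonds, the aryl ethers, the naphthalene and the two stereocentres should be untouched under these mild conditions.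

**Compound list**
1 | (2R)-2-amino-2-phenylethanol [(R)-phenylglycinol] | N[C@@H](CO)c1ccccc1 | starting material
2 | acetaldehyde | CC=O | starting material
3 | (4R)-2-methyl-4-phenyl-1,3-oxazolidine (C2 epimers) | CC1N[C@@H](CO1)c1ccccc1 | intermediate
4 | 3,5-dimethoxybenzyl chloride | COc1cc(CCl)cc(OC)c1 | starting material
5 | (3,5-dimethoxybenzyl)magnesium chloride | COc1cc(C[Mg]Cl)cc(OC)c1 | intermediate
6 | 1,1-diethoxyethane (acetaldehyde diethyl acetal) | CCOC(C)OCC | starting material
7 | (2R)-2-{[(2S)-1-(3,5-dimethoxyphenyl)propan-2-yl]amino}-2-phenylethanol (not isolated) | C[C@@H](Cc1cc(OC)cc(OC)c1)N[C@@H](CO)c1ccccc1 | intermediate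
8 | (4R)-3-[(2S)-1-(3,5-dimethoxyphenyl)propan-2-yl]-2-methyl-4-phenyl-1,3-oxazolidine (C2 epimers; not isolated) | CC1OC[C@@H](c2ccccc2)N1[C@@H](C)Cc1cc(OC)cc(OC)c1 | intermediate
9 | N-[(2S)-1-(3,5-dimethoxyphenyl)propan-2-yl]-N-[(1R)-2-hydroxy-1-phenylethyl]ethaniminium trifluoroacetate (not isolated) | CC=[N+]([C@@H](CO)c1ccccc1)[C@@H](C)Cc1cc(OC)cc(OC)c1.[O-]C(=O)C(F)(F)F | intermediate
10 | (1S,3S)-2-[(1R)-2-hydroxy-1-phenylethyl]-6,8-dimethoxy-1,3-dimethyl-1,2,3,4-tetrahydroisoquinoline | COc1cc(OC)c2c(c1)C[C@H](C)N([C@@H](CO)c1ccccc1)[C@H]2C | intermediate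
11 | (1S,3S)-5-bromo-2-[(1R)-2-hydroxy-1-phenylethyl]-6,8-dimethoxy-1,3-dimethyl-1,2,3,4-tetrahydroisoquinoline | COc1cc(OC)c2c(c1Br)C[C@H](C)N([C@@H](CO)c1ccccc1)[C@H]2C | intermediate
12 | anisole | COc1ccccc1 | starting material
13 | hexacarbonylchromium | O=C=[Cr](=C=O)(=C=O)(=C=O)(=C=O)=C=O | starting material
14 | (2-methoxyphenyl)lithium (not isolated) | [Li]c1ccccc1OC | intermediate
15 | lithium pentacarbonyl[(2-methoxyphenyl)(oxido)methylidene]chromate (not isolated) | [Li+].[O-]C(c1ccccc1OC)=[Cr](=C=O)(=C=O)(=C=O)(=C=O)=C=O | intermediate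
16 | pentacarbonyl[methoxy(2-methoxyphenyl)methylidene]chromium | COC(c1ccccc1OC)=[Cr](=C=O)(=C=O)(=C=O)(=C=O)=C=O | intermediate
17 | propyne | CC#C | starting material
18 | tricarbonyl(4,5-dimethoxy-2-methylnaphthalen-1-ol)chromium (arene complex written as its components; not isolated) | Cc1cc(OC)c2c(OC)cccc2c1O.[Cr].[C-]#[O+].[C-]#[O+].[C-]#[O+] | intermediate
19 | 4,5-dimethoxy-2-methylnaphthalen-1-ol | Cc1cc(OC)c2c(OC)cccc2c1O | intermediate
20 | 4,5-dimethoxy-2-methylnaphthalen-1-yl trifluoromethanesulfonate | Cc1cc(OC)c2c(OC)cccc2c1OS(=O)(=O)C(F)(F)F | intermediate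
21 | 2-(4,5-dimethoxy-2-methylnaphthalen-1-yl)-4,4,5,5-tetramethyl-1,3,2-dioxaborolane | Cc1cc(OC)c2c(OC)cccc2c1B1OC(C)(C)C(C)(C)O1 | intermediate
22 | (1S,3S)-5-(4,5-dimethoxy-2-methylnaphthalen-1-yl)-2-[(1R)-2-hydroxy-1-phenylethyl]-6,8-dimethoxy-1,3-dimethyl-1,2,3,4-tetrahydroisoquinoline | COc1cc(OC)c2c(c1-c1c(C)cc(OC)c3c(OC)cccc13)C[C@H](C)N([C@@H](CO)c1ccccc1)[C@H]2C | intermediate
23 | (1S,3S)-5-(4,5-dimethoxy-2-methylnaphthalen-1-yl)-6,8-dimethoxy-1,3-dimethyl-1,2,3,4-tetrahydroisoquinoline | COc1cc(OC)c2c(c1-c1c(C)cc(OC)c3c(OC)cccc13)C[C@H](C)N[C@H]2C | target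

**Step count and risks**
Total: 10 steps. Longest linear sequence: 6 steps (steps 5, 6, 7, 8, 9 and 10).

Step 3. What may go wrong: loss of stereocontrol in the acid-promoted ring closure, because the hydroxyl-bearing N-substituent keeps re-forming the oxazolidine and may not enforce the trans arrangement as cleanly as a benzyl group; and incomplete addition through α-deprotonation of the chelated imine. The fallback sets out from 7 and comes back to the route at 23. Compound 7 is isolated by quenching the first stage with aqueous NH4Cl instead of acid. Hydrogenolysis (H2, Pd(OH)2/C, MeOH) should give the primary amine (2S)-1-(3,5-dimethoxyphenyl)propan-2-amine F1. Reductive amination with benzaldehyde and NaBH4 should give (2S)-N-benzyl-1-(3,5-dimethoxyphenyl)propan-2-amine F2. A separate Pictet–Spengler reaction with acetaldehyde in CF3CO2H/CH2Cl2, the established trans-selective N-benzyl variant, should give (1S,3S)-2-benzyl-6,8-dimethoxy-1,3-dimethyl-1,2,3,4-tetrahydroisoquinoline F3. Bromination under the conditions of step 4 should give (1S,3S)-2-benzyl-5-bromo-6,8-dimethoxy-1,3-dimethyl-1,2,3,4-tetrahydroisoquinoline F4. Coupling with 21 under the conditions of step 9 should give (1S,3S)-2-benzyl-5-(4,5-dimethoxy-2-methylnaphthalen-1-yl)-6,8-dimethoxy-1,3-dimethyl-1,2,3,4-tetrahydroisoquinoline F5, and hydrogenolysis (H2, Pd/C, MeOH) of F5 should give 23.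

Step 9. What may go wrong: slow transmetalation and reductive elimination at a centre that becomes tetra-ortho-substituted, so that protodeboronation of the electron-rich naphthyl boronate wins. The fallback sets out from 11 and 20 and comes back to the route at 22; it reverses the polarity of the coupling and leaves out the boronate. Compound 11 is deprotonated at oxygen (n-BuLi, 1 equiv, THF, −78 °C), subjected to bromine–lithium exchange (t-BuLi, 2 equiv) and transmetalated with ZnCl2 to the arylzinc reagent [(1S,3S)-2-[(1R)-2-(lithiooxy)-1-phenylethyl]-6,8-dimethoxy-1,3-dimethyl-1,2,3,4-tetrahydroisoquinolin-5-yl]zinc chloride F6. A Negishi coupling of F6 with triflate 20 (Pd2(dba)3, RuPhos, THF/NMP, 70 °C) should give 22 after aqueous work-up.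

Step 10. What may go wrong: sluggish hydrogenolysis at the crowded tertiary amine, with competing cleavage of the benzylic C1–N bond of the electron-rich ring A when the conditions are forced. The fallback sets out from 22 and comes back to the route at 23; it removes the auxiliary by oxidation instead of reduction. Pb(OAc)4 in CH2Cl2/MeOH at 0 °C should cleave the 1,2-amino alcohol, with loss of formaldehyde, to the iminium salt (1S,3S)-2-benzylidene-5-(4,5-dimethoxy-2-methylnaphthalen-1-yl)-6,8-dimethoxy-1,3-dimethyl-1,2,3,4-tetrahydroisoquinolin-2-ium acetate F7, and aqueous HCl followed by basification should hydrolyse F7 to 23 and benzaldehyde.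

**Further compounds**
F1 | step 3 | (2S)-1-(3,5-dimethoxyphenyl)propan-2-amine | C[C@H](N)Cc1cc(OC)cc(OC)c1
F2 | step 3 | (2S)-N-benzyl-1-(3,5-dimethoxyphenyl)propan-2-amine | C[C@H](NCc1ccccc1)Cc1cc(OC)cc(OC)c1
F3 | step 3 | (1S,3S)-2-benzyl-6,8-dimethoxy-1,3-dimethyl-1,2,3,4-tetrahydroisoquinoline | COc1cc(OC)c2c(c1)C[C@H](C)N(Cc1ccccc1)[C@H]2C
F4 | step 3 | (1S,3S)-2-benzyl-5-bromo-6,8-dimethoxy-1,3-dimethyl-1,2,3,4-tetrahydroisoquinoline | COc1cc(OC)c2c(c1Br)C[C@H](C)N(Cc1ccccc1)[C@H]2C
F5 | step 3 | (1S,3S)-2-benzyl-5-(4,5-dimethoxy-2-methylnaphthalen-1-yl)-6,8-dimethoxy-1,3-dimethyl-1,2,3,4-tetrahydroisoquinoline | COc1cc(OC)c2c(c1-c1c(C)cc(OC)c3c(OC)cccc13)C[C@H](C)N(Cc1ccccc1)[C@H]2C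
F6 | step 9 | [(1S,3S)-2-[(1R)-2-(lithiooxy)-1-phenylethyl]-6,8-dimethoxy-1,3-dimethyl-1,2,3,4-tetrahydroisoquinolin-5-yl]zinc chloride | COc1cc(OC)c2c(c1[Zn]Cl)C[C@H](C)N([C@@H](CO[Li])c1ccccc1)[C@H]2C
F7 | step 10 | (1S,3S)-2-benzylidene-5-(4,5-dimethoxy-2-methylnaphthalen-1-yl)-6,8-dimethoxy-1,3-dimethyl-1,2,3,4-tetrahydroisoquinolin-2-ium acetate | COc1cc(OC)c2c(c1-c1c(C)cc(OC)c3c(OC)cccc13)C[C@H](C)[N+](=Cc1ccccc1)[C@H]2C.CC(=O)[O-]
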